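Retrosynthetic overview
1. Numbering: ring B = C5–C6–C7–C8–C9–C10 (C9 = C(Me)(C11H2Ar), C8 = CHMe, C5 = C–Me, C10 = CH). Ring A = C1–C2–C3(=O)–C4–C5–C10. The side chain on C4 is C1′H2–C2′H2–C3′O2H.
2. Enabling feature: ring B carries four contiguous stereocentres C5, C10, C9, C8, with C11, H-10 and 8-Me on one face and 5-Me and 9-Me on the other. This is the endo imprint of an (E)-2-methylenal (C9=C10, C11 = CHO) on an (E,E)-diene (C5=C6–C7=C8), so C8–C9 and C5–C10 are cut together (intramolecular Diels–Alder).
3. The 1,5-keto acid C3(=O)/C3′O2H is the seco form of a cyclopentanone. A temporary bond C3–C3′ makes a ring C3–C4–C1′–C2′–C3′ that locks the tether, carries the only preset stereocentre (C4) and is cut late by ozonolysis of its enol silane.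
4. The triene comes from cyclopentenone by three C–C bond formations: asymmetric 1,4-addition of a hexadienyl metal (C4–C5), Mukaiyama–Michael addition to acrolein (C3–C2) and Wittig olefination (C10=C9). The arene enters at C11 as an aryllithium, and C11–O is removed by a radical.
5. Ring order: temporary five-membered ring (bought), then rings A and B together in the key step, then the five-membered ring is opened, then global hydrogenation.

Key step: step 6

Assumption: the stereodescriptors of the SMILES are taken literally, so 8-Me is cis to C11 and trans to 9-Me on a trans-decalin, and the C4 side chain is equatorial.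

Step 1
Reactants: 1 (E)-but-2-enal
Product: 2 (3E)-1,1-dibromopenta-1,3-diene
Conditions: CBr4, PPh3, CH2Cl2, 0 °C
Reagents that add atoms: carbon tetrabromide BrC(Br)(Br)Br
Why: Ramirez dibromo-olefination (first stage of the Corey–Fuchs alkyne synthesis), in which Ph3P=CBr2 made in the flask attacks only the aldehyde carbon of the enal, so the E alkene is carried over unchanged and no stereocentre is formed.

Step 2
Reactants: 2 (3E)-1,1-dibromopenta-1,3-diene
Product: 4 (2E)-hex-2-en-4-yne, via lithium pentenynide 3 (not isolated)
Conditions: n-BuLi (2.1 equiv), THF, −78 °C; then MeI, −78 °C to rt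
Reagents that add atoms: iodomethane CI
Why: Second stage of the Corey–Fuchs sequence, in which Br/Li exchange and loss of LiBr (Fritsch–Buttenberg–Wiechell shift) give the lithium acetylide and SN2 methylation caps the alkyne, the volatile product being kept as a distilled THF solution.

Step 3
Reactants: 4 (2E)-hex-2-en-4-yne; 5 cyclopent-2-en-1-one
Product: 7 {[(3R)-3-[(2E,4E)-hexa-2,4-dien-2-yl]cyclopent-1-en-1-yl]oxy}trimethylsilane, via dienylzirconocene chloride 6 (not isolated)
Conditions: Cp2Zr(H)Cl, THF, rt; then 5, Me3SiCl, [Rh(cod)(MeCN)2]BF4 (5 mol %), (R)-BINAP (6 mol %), THF, rt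
Reagents that add atoms: chlorotrimethylsilane C[Si](C)(C)Cl
Why: Syn hydrozirconation should put Zr on the methyl-bearing alkyne carbon (the smaller substituent) and fix the 2E geometry, and the rhodium/(R)-BINAP-catalysed asymmetric 1,4-addition of the alkenylzirconocene, turned over by Me3SiCl, should set C4 as R by catalyst control of the enone face and deliver the enolate regiospecifically as its silyl ether.

Step 4
Reactants: 7 silyl enol ether; 8 prop-2-enal (acrolein)
Product: 9 3-{(1S,2R)-2-[(2E,4E)-hexa-2,4-dien-2-yl]-5-oxocyclopentyl}propanal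
Conditions: 8, BF3·OEt2 (0.2 equiv), i-PrOH (1 equiv), CH2Cl2, −78 °C
Reagents that add atoms: none
Why: Mukaiyama–Michael addition, in which the regiodefined enol silane attacks the β-carbon of the activated acrolein from the ring face opposite to the dienyl group while i-PrOH takes over the silyl group, so C3 should result trans to C4, which is also the thermodynamic arrangement of this epimerisable centre.

Step 5
Reactants: 9 keto aldehyde; 10 2-(triphenyl-λ5-phosphanylidene)propanal
Product: 11 (2E)-5-{(1S,2R)-2-[(2E,4E)-hexa-2,4-dien-2-yl]-5-oxocyclopentyl}-2-methylpent-2-enal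
Conditions: toluene, 50 °C
Reagents that add atoms: none
Why: Wittig olefination with a stabilised ylide, which reacts with the aldehyde only (the ketone is inert) and should give the E trisubstituted enal.

Step 6
Reactants: 11 trienal with the temporary cyclopentanone ring
Product: 12 tricyclic keto aldehyde (trans-fused Δ6-octalin, trans-fused at C3–C4 to the cyclopentanone; 9-CHO, H-10, 8-Me and H-4 on one face; 5-Me, 9-Me and H-3 on the other)
Conditions: Me2AlCl (2.2 equiv), CH2Cl2, −78 to −20 °C; aq potassium sodium tartrate
Reagents that add atoms: none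
Why: Type 1 intramolecular Diels–Alder reaction of a 2,8,10-trienal, in which Me2AlCl binds the aldehyde (a second equivalent occupies the ketone), lowers the LUMO of C9=C10, and the s-cis diene C5=C6–C7=C8 adds suprafacially to form C5–C10 and C8–C9 in one concerted, asynchronous event, the closest known reactions being Lewis-acid-promoted cyclisations of (E)-2-methyl-2,8,10-trienals to trans-octalins with a quaternary C(Me)CHO centre. Ring B closes as the six-membered [4+2] ring through C8–C9 and C5–C10, and ring A closes in the fused mode through C5–C10 as the four-atom tether C1–C4 folds into a chair. C9 and C10 keep the E geometry of the enal (CHO cis to H-10, 9-Me cis to C1), and C5 and C8 keep the E,E geometry of the diene (C4 and 8-Me outside and hence cis, 5-Me inside). The endo orientation of the complexed CHO, which is the same transition state that holds the tether anti and gives the trans ring fusion, places CHO, H-10 and 8-Me on one face and 5-Me and 9-Me on the other. The diene face is fixed by the temporary ring, because a trans-fused cyclopentanone can only span two equatorial bonds of the nascent chair (H-4 axial), so 5-Me must become axial anti to H-4 and the single preset centre C4 dictates all four new ones. The step needs endo over exo selectivity and enough reactivity to overcome the inside methyl group and the developing 1,3-diaxial 5-Me/9-Me contact, which strong activation of the α-methyl enal, the short tether and the rigid ring are meant to secure, and no other diene–dienophile pairing is geometrically possible.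

Step 7
Reactants: 12 tricyclic keto aldehyde
Product: 13 tert-butyldimethylsilyl enol ether of 12 (C3=C3′ double bond at the ring fusion, aldehyde intact)
Conditions: TBSOTf, Et3N, CH2Cl2, 0 °C to rt
Reagents that add atoms: tert-butyldimethylsilyl triflate CC(C)(C)[Si](C)(C)OS(=O)(=O)C(F)(F)F
Why: Soft enolisation and O-silylation under equilibrating conditions, in which the aldehyde on quaternary C9 cannot enolise and the tetrasubstituted C3=C3′ isomer should be favoured because it is the more substituted alkene and relieves the strain of the trans-fused hydrindanone, so the ketone is masked and the later cleavage site is marked (the C3 stereocentre, not needed in the target, disappears).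

Step 8
Reactants: 14 2-bromo-6-methylphenol
Product: 15 2-bromo-6-methyl-1,4-benzoquinone
Conditions: O2 (1 atm), Co(salen) (10 mol %), DMF, rt
Reagents that add atoms: dioxygen O=O
Why: Cobalt–salen-catalysed aerobic oxidation of a 2,6-disubstituted phenol to the para-quinone, the free para position being the only site open to oxygenation.

Step 9
Reactants: 15 2-bromo-6-methyl-1,4-benzoquinone
Product: 17 2,5-bis(benzyloxy)-1-bromo-3-methylbenzene, via bromomethylhydroquinone 16 (not isolated)
Conditions: Na2S2O4, THF/H2O, rt; then BnBr, K2CO3, DMF, 60 °C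
Reagents that add atoms: benzyl bromide BrCc1ccccc1
Why: Dithionite reduction of the quinone followed by double Williamson etherification, benzyl being chosen because it falls in the final hydrogenation.

Step 10
Reactants: 17 aryl bromide; 13 enol silane aldehyde
Product: 21 S-methyl xanthate of the C11 carbinol (both C11 epimers), via aryllithium 18 (not isolated), via lithium alkoxide 19 (not isolated), via lithium xanthate 20 (not isolated)
Conditions: 17, n-BuLi, THF, −78 °C; then 13, −78 to 0 °C; then CS2, 0 °C to rt; then MeI, rt
Reagents that add atoms: carbon disulfide S=C=S; iodomethane CI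
Why: Br/Li exchange, 1,2-addition of the aryllithium to the non-enolisable neopentyl aldehyde (the enol silane is inert) and xanthate formation from the alkoxide in the same flask, the new carbinol centre C11 being formed without control and erased in the next step.

Step 11
Reactants: 21 xanthate
Product: 22 C11-deoxygenated enol silane (C11H2 links C9 to the dibenzyloxytolyl ring)
Conditions: Bu3SnH, AIBN (cat), toluene, 100 °C
Reagents that add atoms: none
Why: Barton–McCombie deoxygenation, in which the stannyl radical adds to C=S and the released benzylic C11 radical takes H from Bu3SnH, a radical path that avoids the Wagner–Meerwein shifts a C11 cation next to quaternary C9 would invite.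

Step 12
Reactants: 22 enol silane
Product: 23 Δ6 keto acid with both phenols benzylated (C3=O, C3′O2H, temporary ring opened)
Conditions: O3 (1 equiv), CH2Cl2, −78 °C; then Me2S, −78 °C to rt; H2O
Reagents that add atoms: ozone [O-][O+]=O
Why: Ozonolysis of a silyl enol ether, in which the tetrasubstituted, oxygen-activated C3=C3′ bond should be by far the most nucleophilic π bond (C6=C7 is only disubstituted and shielded by C5 and C8, while the arene and benzyl ethers react much more slowly at −78 °C), so one equivalent cuts the temporary bond to C3=O and a silyl ester that hydrolyses on work-up, and C4 stays equatorial because no base or strong acid follows.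

Step 13
Reactants: 23 dibenzyl keto acid
Product: 24 target CNP0167047.1
Conditions: H2 (3 atm), Pd(OH)2/C, EtOAc/EtOH, rt; work-up under argon
Reagents that add atoms: none
Why: Heterogeneous hydrogenation and hydrogenolysis, in which saturation of C6=C7 creates no stereocentre, both O-benzyl groups leave as toluene, and the ketone and acid are inert to palladium at room temperature.

Compound list
1 | (E)-but-2-enal | C/C=C/C=O | starting material
2 | (3E)-1,1-dibromopenta-1,3-diene | C/C=C/C=C(Br)Br | intermediate
3 | lithium (3E)-pent-3-en-1-yn-1-ide | C/C=C/C#C[Li] | intermediate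
4 | (2E)-hex-2-en-4-yne | C/C=C/C#CC | intermediate
5 | cyclopent-2-en-1-one | O=C1C=CCC1 | starting material
6 | chlorobis(cyclopentadienyl)[(2E,4E)-hexa-2,4-dien-2-yl]zirconium | C/C=C/C=C(\C)[Zr](Cl)(C1C=CC=C1)C1C=CC=C1 | intermediate
7 | {[(3R)-3-[(2E,4E)-hexa-2,4-dien-2-yl]cyclopent-1-en-1-yl]oxy}trimethylsilane | C[Si](C)(C)OC1=C[C@H](/C(C)=C/C=C/C)CC1 | intermediate
8 | prop-2-enal | C=CC=O | starting material
9 | 3-{(1S,2R)-2-[(2E,4E)-hexa-2,4-dien-2-yl]-5-oxocyclopentyl}propanal | O=CCC[C@@H]1C(=O)CC[C@H]1/C(C)=C/C=C/C | intermediate
10 | 2-(triphenyl-λ5-phosphanylidene)propanal | CC(C=O)=P(c1ccccc1)(c1ccccc1)c1ccccc1 | starting material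
11 | (2E)-5-{(1S,2R)-2-[(2E,4E)-hexa-2,4-dien-2-yl]-5-oxocyclopentyl}-2-methylpent-2-enal | O=C/C(C)=C/CC[C@@H]1C(=O)CC[C@H]1/C(C)=C/C=C/C | intermediate
12 | tricyclic keto aldehyde (Diels–Alder adduct) | O=C[C@]1(C)[C@H]2CC[C@@H]3C(=O)CC[C@H]3[C@]2(C)C=C[C@@H]1C | intermediate
13 | TBS enol ether of 12 (C3=C3′) | O=C[C@]1(C)[C@H]2CCC3=C(O[Si](C)(C)C(C)(C)C)CC[C@H]3[C@]2(C)C=C[C@@H]1C | intermediate
14 | 2-bromo-6-methylphenol | Cc1cccc(Br)c1O | starting material
15 | 2-bromo-6-methyl-1,4-benzoquinone | CC1=CC(=O)C=C(Br)C1=O | intermediate
16 | 2-bromo-6-methylbenzene-1,4-diol | Cc1cc(O)cc(Br)c1O | intermediate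
17 | 2,5-bis(benzyloxy)-1-bromo-3-methylbenzene | Cc1cc(OCc2ccccc2)cc(Br)c1OCc1ccccc1 | intermediate
18 | [2,5-bis(benzyloxy)-3-methylphenyl]lithium | Cc1cc(OCc2ccccc2)cc([Li])c1OCc1ccccc1 | intermediate
19 | lithium alkoxide of the C11 carbinol | Cc1cc(OCc2ccccc2)cc(C(O[Li])[C@]2(C)[C@H]3CCC4=C(O[Si](C)(C)C(C)(C)C)CC[C@H]4[C@]3(C)C=C[C@@H]2C)c1OCc1ccccc1 | intermediate
20 | lithium xanthate of the C11 carbinol | Cc1cc(OCc2ccccc2)cc(C(OC(=S)S[Li])[C@]2(C)[C@H]3CCC4=C(O[Si](C)(C)C(C)(C)C)CC[C@H]4[C@]3(C)C=C[C@@H]2C)c1OCc1ccccc1 | intermediate
21 | S-methyl xanthate of the C11 carbinol | Cc1cc(OCc2ccccc2)cc(C(OC(=S)SC)[C@]2(C)[C@H]3CCC4=C(O[Si](C)(C)C(C)(C)C)CC[C@H]4[C@]3(C)C=C[C@@H]2C)c1OCc1ccccc1 | intermediate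
22 | C11-deoxygenated enol silane | Cc1cc(OCc2ccccc2)cc(C[C@]2(C)[C@H]3CCC4=C(O[Si](C)(C)C(C)(C)C)CC[C@H]4[C@]3(C)C=C[C@@H]2C)c1OCc1ccccc1 | intermediate
23 | Δ6 keto acid, dibenzyl ether | Cc1cc(OCc2ccccc2)cc(C[C@]2(C)[C@H]3CCC(=O)[C@@H](CCC(=O)O)[C@]3(C)C=C[C@@H]2C)c1OCc1ccccc1 | intermediate
24 | CNP0167047.1 | Cc1cc(O)cc(C[C@]2(C)[C@H]3CCC(=O)[C@@H](CCC(=O)O)[C@]3(C)CC[C@@H]2C)c1O | target

Total step count: 13. Longest linear sequence: 11 (steps 1–7 and 10–13).

Steps most likely to fail

Step 6.
- What may go wrong: the cycloaddition may be too slow because the methyl group on the inner position of C5 depopulates the s-cis diene. The exo mode may compete because it avoids the developing 5-Me/9-Me contact. The Lewis acid may also polymerise the diene.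
- Fallback (from 11, back at 12): the neutral Lewis acid complex is replaced by a cationic dienophile. Both carbonyl groups of 11 are converted with 1,2-bis(trimethylsilyloxy)ethane and catalytic Me3SiOTf at −78 °C into the bis(1,3-dioxolane) of the trienal F1. More Me3SiOTf at −78 to −40 °C ionises the allylic acetal to a vinyl oxocarbenium ion, a much stronger dienophile (ionic Diels–Alder reaction). Reclosure of the acetal gives the tricyclic bis(1,3-dioxolane) F2. Aqueous acid hydrolysis of both acetals returns 12.

Step 3.
- What may go wrong: regiocontrol in the hydrozirconation may be incomplete. Transfer of the α-branched alkenyl group from zirconium to rhodium may be slow. Enantioselectivity may be eroded by an uncatalysed background reaction. The trimethylsilyl ether may be hydrolysed prematurely.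
- Fallback (from 4 through 6, back at 9, replacing steps 3 and 4): catalyst control is replaced by auxiliary control.
  - Iodinolysis of 6 gives (2E,4E)-2-iodohexa-2,4-diene F3, which can be freed of any regioisomer.
  - I/Mg exchange with i-PrMgCl·LiCl gives, with retention, the dienylmagnesium chloride F4.
  - F4 is added to the ZnBr2 chelate of enantiopure (S)-2-[(4-methylphenyl)sulfinyl]cyclopent-2-en-1-one F5, whose aryl group blocks one face. This gives the β-keto sulfoxide F6 with the S centre at C4.
  - This soft carbon acid adds at C3, anti to the dienyl group, to acrolein 8 under catalytic Et3N (Michael addition) to give the quaternary sulfinyl keto aldehyde F7.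
  - Reductive C–S cleavage with aluminium amalgam in aqueous THF gives 9.

Step 12.
- What may go wrong: ozone may over-oxidise C6=C7, the electron-rich arene or the benzyl ethers. Any silylation toward C2′ in step 7 would also direct the cut to the wrong bond.
- Fallback (from 22, back at 24): the enol silane is treated only as a protecting group, and the cleavage site is chosen by migratory aptitude instead.
  - TBAF/AcOH gives the cyclopentanone F8 (C3 epimers converge later).
  - Baeyer–Villiger oxidation with Me3SiOOSiMe3 and catalytic Me3SiOTf, a reagent that spares C=C bonds, inserts oxygen on the more substituted side and gives the δ-lactone F9.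
  - KOH opens the lactone to the potassium hydroxy carboxylate F10, which is alkylated without acidification by BnBr in DMF to the benzyl hydroxy ester F11.
  - Dess–Martin oxidation gives the benzyl keto ester F12.
  - The hydrogenation of step 13 then removes three benzyl groups and the alkene to give 24.

Further compounds
F1 | step 6 | bis(1,3-dioxolane) of 11 | O1CCOC1/C(C)=C/CC[C@@H]2C3(OCCO3)CC[C@H]2/C(C)=C/C=C/C
F2 | step 6 | bis(1,3-dioxolane) of 12 | O1CCOC1[C@]2(C)[C@H]3CC[C@@H]4C5(OCCO5)CC[C@H]4[C@]3(C)C=C[C@@H]2C
F3 | step 3 | (2E,4E)-2-iodohexa-2,4-diene | C/C=C/C=C(\C)I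
F4 | step 3 | [(2E,4E)-hexa-2,4-dien-2-yl]magnesium chloride | C/C=C/C=C(\C)[Mg]Cl
F5 | step 3 | (S)-2-[(4-methylphenyl)sulfinyl]cyclopent-2-en-1-one | O=C1CCC=C1[S@@](=O)c1ccc(C)cc1
F6 | step 3 | (3S)-3-[(2E,4E)-hexa-2,4-dien-2-yl]-2-[(4-methylphenyl)sulfinyl]cyclopentan-1-one (C3 epimers, sulfur unchanged) | O=C1CC[C@@H](/C(C)=C/C=C/C)C1[S@@](=O)c1ccc(C)cc1
F7 | step 3 | acrolein Michael adduct of F6 (propanal chain trans to the dienyl group) | O=CCC[C@]1([S@@](=O)c2ccc(C)cc2)C(=O)CC[C@H]1/C(C)=C/C=C/C
F8 | step 12 | cyclopentanone from desilylation of 22 (C3 epimers) | Cc1cc(OCc2ccccc2)cc(C[C@]2(C)[C@H]3CCC4C(=O)CC[C@H]4[C@]3(C)C=C[C@@H]2C)c1OCc1ccccc1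
F9 | step 12 | δ-lactone (O between C3 and C3′) | Cc1cc(OCc2ccccc2)cc(C[C@]2(C)[C@H]3CCC4OC(=O)CC[C@H]4[C@]3(C)C=C[C@@H]2C)c1OCc1ccccc1
F10 | step 12 | potassium 3-hydroxy carboxylate | Cc1cc(OCc2ccccc2)cc(C[C@]2(C)[C@H]3CCC(O)[C@@H](CCC(=O)[O-])[C@]3(C)C=C[C@@H]2C)c1OCc1ccccc1.[K+]
F11 | step 12 | benzyl hydroxy ester | Cc1cc(OCc2ccccc2)cc(C[C@]2(C)[C@H]3CCC(O)[C@@H](CCC(=O)OCc4ccccc4)[C@]3(C)C=C[C@@H]2C)c1OCc1ccccc1
F12 | step 12 | benzyl keto ester | Cc1cc(OCc2ccccc2)cc(C[C@]2(C)[C@H]3CCC(=O)[C@@H](CCC(=O)OCc4ccccc4)[C@]3(C)C=C[C@@H]2C)c1OCc1ccccc1
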